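In this stirred vessel of constant volume, I read the target peak in percent of the starting material charged, and the charges of the three earlier runs differ in partner.

| flask | starting material | partner | protic impurity | free catalyst | remark | time |
|---|---|---|---|---|---|---|
| larch | 20 mM | 22 mM | 2 mM | 3 mM | run made earlier |  |
| alder | 20 mM | 11 mM | 2 mM | 3 mM | run made earlier |  |
| cedar | 20 mM | 44 mM | 2 mM | 3 mM | run made earlier |  |
| Thursday's | 20 mM (fed, over 25 h) | 22.0 mM | 2.00 mM | 3.0 mM | all else is in the flask from the start; the feed brings no volume worth counting | 5.0 d |
| Saturday's | 20 mM | 22.0 mM | 2.00 mM | 3.0 mM | everything together at the start | 5.0 d |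
| Wednesday's | 20 mM | 22.0 mM (fed, over 25 h) | 2.00 mM | 3.0 mM | all else is in the flask from the start; the feed brings no volume worth counting | 5.0 d |

- larch (time / d: target / %, starting material / %): 0.333: 1.7, 83.7; 1.04: 8.4, 74.8; 1.67: 16.6, 66.6; 2.50: 23.7, 57.8; 4.00: 32.4, 46.5; 5.00: 32.4, 40.3
- alder (time / d: target / %, starting material / %): 0.250: 0.6, 87.0; 0.417: 0.9, 84.0; 0.625: 3.6, 80.7; 1.04: 8.9, 73.1; 1.67: 16.9, 66.4; 3.00: 23.1, 57.0
- cedar (time / d: target / %, starting material / %): 0.500: 4.5, 83.6; 1.04: 9.8, 74.7; 1.67: 16.6, 66.2; 2.08: 18.9, 61.5; 2.50: 23.2, 55.3; 3.00: 28.0, 51.6

(each reading ± 1 percentage point)

* the best flask by amount of target, in percent of the starting material charged; "all alike" if 1.5 percentage points covers them all (Thursday's / Saturday's / Wednesday's / all alike)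
* amount of target at the end, in percent of the starting material charged, Thursday's
* amount of target at the end, in percent of the starting material charged, Saturday's
* amount of target at the end, in percent of the starting material charged, Wednesday's



The larch target curve reads as a short lag, a straight stretch, a knee and a level. On the straight stretch, larch climbs at 2.10 mM/d. At 1.67 d, alder, larch and cedar read 16.9%, 16.6% and 16.6%, so up to that time the climb reads as zero order in partner, within the scatter. Later the runs part: at 3.00 d, alder reads 4.62 mM of target from 11 mM of partner, less than the 5.60 mM that cedar reads at 3.00 d.

I therefore assume that partner also has a first-order loss, with constant k, beside a constant demand equal to the slope. I define the break-even level a as the slope divided by k, the c_partner at which loss and target formation consume partner at equal rates. Target made until c_partner reaches zero is then a times the natural logarithm of one plus charge over a. Taking alder's last reading as its level gives a of about 2.93 mM, a reading that carries the scatter, and k of 0.715 /d. For larch, this puts the knee near 2.99 d and the level at 31.4%, against the larch reading of 32.4% at 5.00 d.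

Saturday's has the charges of larch, so I keep that level. For Wednesday's, I reckon c_partner at 14.0 mM when the feed ends, which gives 36.6%. For Thursday's, I assume a halved slope during the feed, and I reckon c_partner at 9.36 mM when the feed ends, which gives 26.5%. My reckoning therefore ranks Wednesday's first.

The forecast gives 25% for Thursday's, 34% for Saturday's and 33.5% for Wednesday's, and names Saturday's, holding that “Feeding partner should change little”.

The flasks give 29.1% for Thursday's, 32.6% for Saturday's and 35.8% for Wednesday's, so Wednesday's is best. Decomposed reagent at 5.00 d stands at 12.9 mM in Wednesday's against 14.1 mM in Saturday's. Putting Wednesday's state at 1.04 d through the same logarithm with a, with 10.3% target and 68.2% of the partner charge, gives 36.9%.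

    starting material + free catalyst → free catalyst + open intermediate (k = 2.60 /M/h)
    free catalyst + open intermediate ⇌ catalyst intermediate (K = 4800 /M, k = 46.0 /M/h)
    partner + catalyst intermediate → free catalyst + target (k = 120 /M/h)
    starting material + protic impurity → quenched substrate (k = 33.0 /M/h)
    partner → decomposed reagent (k = 0.0220 /h)
    partner + target → over-reaction product (k = 0.590 /M/h)

For the neighbour of Wednesday's charged with 34 mM of starting material, I scale the slope and a with the charge and keep k, so a becomes 4.99 mM and the reckoning gives 29.6%. That flask computes to 29.2%.

The earlier runs and the new flask were computed with made-up constants; noise was put on by code.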